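**Assumptions (one line each)**
- The target has no stereocentres. Its only stereochemistry is the geometry of the five internal trisubstituted alkenes, all E. The terminal prenyl alkene has no E/Z descriptor.
- All-trans hexaprenol (C30) is taken to be available as a specialty isoprenoid. Q0 (2,3-dimethoxy-5-methylbenzoquinone) is a standard catalogue chemical.

## Retrosynthetic overview
1. No ring is formed. The fully substituted aromatic core comes from commercial Q0.
2. The only C–C bond disconnected is aryl C6–CH2 of the side chain. This is a Friedel–Crafts-type allylation of 2,3-dimethoxy-5-methylhydroquinone (2) at its only free ring position, using all-E hexaprenol (3).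
3. The E geometry of all five internal alkenes is carried in unchanged from 3.
4. Hydroquinone 2 comes from reduction of Q0 (1), so the final product is the ubiquinol directly, with no late-stage redox step.

## Route

**Step 1**
- Reactants: 1, 2,3-dimethoxy-5-methyl-1,4-benzoquinone (Q0)
- Product: 2, 2,3-dimethoxy-5-methylbenzene-1,4-diol (Q0H2)
- Conditions: Na2S2O4 (2.5 equiv), Et2O/H2O 1:1, rt, 15 min, Ar
- Reagents that add atoms: none. The product gains only H, from water.
- Why: Dithionite reduces the quinone to the hydroquinone by two-electron reduction. The ring carries no stereochemistry, and the methoxy groups and methyl are untouched.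

**Step 2**
- Reactants: 2, Q0H2 (2 equiv); 3, (2E,6E,10E,14E,18E)-hexaprenol (1 equiv)
- Product: 4, ubiquinol-6
- Conditions: BF3·OEt2 (1 equiv), 1,4-dioxane, 40 °C, 3 h, Ar. Work up with aqueous Na2S2O4, then chromatograph on silica under Ar.
- Reagents that add atoms: none. The hexaprenyl group comes from reactant 3, and BF3 is a promoter that is not incorporated.
- Why: BF3 ionises the primary allylic alcohol to an allyl cation equivalent. The electron-rich hydroquinone (2) attacks through its only free ring carbon (C6, ortho to OH) at the unhindered CH2 terminus, in a Friedel–Crafts allylation. This keeps the linear isoprenoid chain. No new stereocentre forms, and the E geometry of all five internal alkenes is inherited from 3. Because the hydroquinone oxidation level is kept, no further redox step is needed.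

## Checks performed
- **Ring:** The ring is six-membered with substituents in the order OMe, OH, Me, chain, OH, OMe. This matches the target SMILES. The two OH groups are para, and the chain is flanked by OH and Me.
- **Chain:** The chain has 30 carbons, six isoprene units, five E alkenes plus the terminal prenyl. This matches the target.
- **Atom count:** Atoms balance. Compound 2 (C9H12O4) plus compound 3 (C30H50O) gives compound 4 (C39H60O4) plus H2O.
- **Functional groups:** The methyl ethers and the polyene survive BF3 at 40 °C with a short reaction time. Na2S2O4 does not touch the alkenes.
- **Stereochemistry:** The alkene geometry is set in the starting material 3 and is not altered in the route.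

## Compound list
1 | 2,3-dimethoxy-5-methyl-1,4-benzoquinone (Q0) | COC1=C(OC)C(=O)C(C)=CC1=O | starting material
2 | 2,3-dimethoxy-5-methylbenzene-1,4-diol (Q0H2) | COc1c(OC)c(O)c(C)cc1O | intermediate
3 | (2E,6E,10E,14E,18E)-3,7,11,15,19,23-hexamethyltetracosa-2,6,10,14,18,22-hexaen-1-ol (all-trans hexaprenol) | OC/C=C(\C)CC/C=C(\C)CC/C=C(\C)CC/C=C(\C)CC/C=C(\C)CCC=C(C)C | starting material
4 | ubiquinol-6 (2,3-dimethoxy-5-methyl-6-[(all-E)-hexaprenyl]benzene-1,4-diol) | COc1c(O)c(C)c(C/C=C(\C)CC/C=C(\C)CC/C=C(\C)CC/C=C(\C)CC/C=C(\C)CCC=C(C)C)c(O)c1OC | target

## Totals
- Total steps: 2
- Longest linear sequence: 2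

## Three steps most likely to fail, with fallbacks
1. **Step 2, BF3 allylation.**
   - Risk: moderate yield, because of chromane formation from cyclisation onto the first alkene, O-allylation, and some E→Z isomerisation.
   - Fallback (different approach): ortho-lithiate 1,2,3,4-tetramethoxy-5-methylbenzene and couple it with hexaprenyl bromide under CuI catalysis. Then oxidatively demethylate with CAN to give CoQ6, and reduce with Na2S2O4.
2. **Step 1 and handling of hydroquinone 2.**
   - Risk: 2 air-oxidises back to Q0 during isolation and use, which lowers the effective stoichiometry in step 2.
   - Fallback (different approach): avoid the free hydroquinone. Couple Q0 itself with hexaprenyl-SnBu3 under BF3 (allylstannane–quinone coupling) to give CoQ6, then reduce.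
3. **Isolation of 4.**
   - Risk: the electron-rich ubiquinol oxidises to CoQ6 on silica or in air.
   - Fallback (different end-game): deliberately oxidise the crude product to the stable quinone (Ag2O or air), purify and store it as CoQ6, then reduce with Na2S2O4 immediately before use.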